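Count the charge, not the percent.

| flask | X | remark | time |
|---|---|---|---|
| south | 0.48 M | run made earlier |  |
| south-west | 0.73 M | run made earlier |  |
| flask | 0.97 M |  | 4.0 d |

| run | time / d | G / % | E / % |
|---|---|---|---|
| south | 0.208 | 4 | 18 |
| south | 0.625 | 4 | 33 |
| south | 1.04 | 6 | 40 |
| south | 1.67 | 5 | 40 |
| south | 2.50 | 3 | 41 |
| south | 3.00 | 5 | 41 |
| south-west | 0.208 | 2 | 11 |
| south-west | 0.625 | 5 | 23 |
| south-west | 1.04 | 3 | 25 |
| south-west | 1.67 | 4 | 25 |
| south-west | 2.50 | 4 | 26 |
| south-west | 3.00 | 4 | 27 |

(scatter of a reading: 1.5 percentage points)

- as a solid, counted per litre of solution: X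
- the numbers in the tables scatter with a standard deviation of 1.5 percentage points
- steps under discussion: G <-> E; D <-> E; X <-> D; D <-> G
- at the start none of X is in solution
- what has only dissolved of X counts as not reacted

- amount of G at 4.0 d, in percent of the X charged
- amount of E at 4.0 d, in percent of the X charged

E stands flat from about 1.04 d in both runs, so I read thermodynamic rather than kinetic control and take the last readings as plateaus. In the south run 41% of the charge is cE = 0.197 M. In the south-west run 27% is 0.197 M, so the percent falls while cE stays. I take 0.197 M as the plateau cE.

For the new flask I fold this into one number, the load, the charge of X divided by the plateau cE 4.93. E in percent of the charge is then one over the load, 20.3%.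

Is one number enough? From the south run alone, the south-west charge gives 27.0% of E, and that run reads 27%. G needs its own plateau, 0.0266 M, which gives 2.74% in this flask. I assume undissolved X stays in this flask, whose charge is larger than either earlier one.

The forecast says 20% of E (18.5% to 21.5%) and 2.5% of G (1.7% to 3.4%), a G lower than mine, and it holds that “4 d is well past the plateau”.

The flask gives 20.0% of E and 2.62% of G.

    G ⇌ E (k = 0.00140 /min)
    D ⇌ E (K = 2.90, k = 0.00790 /min)
    X ⇌ D, rate k3*(cs3 - [D]) while solid is left; crystals form when [D] > cs3 (solubility = 0.0670 M, k = 0.0310 /min)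
    D ⇌ G (K = 0.380, k = 0.0190 /min)

Undissolved X in this flask stands at 70.4% of the charge at 4.00 d. A neighbour flask charged with 0.24 M has a load of 1.22, and one over that is 82.1%. At 4.00 d that neighbour holds 67.8% of E, 23.4% of D and 8.88% of G, with undissolved X at 0%.

The readings come from a simulation on assumed constants; scatter was added.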